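The data are simulated with constants of no real substance; scatter was added.

If a trace of impurity takes catalyst mole for mole, keep the books on the catalyst first.

| setting | dawn | dusk | flask |
|---|---|---|---|
| left-handed substrate | 0.26 M | 0.38 M | 0.51 M |
| right-handed substrate | 0.26 M | 0.38 M | 0.51 M |
| coupling partner | 4 equiv | 4 equiv | 4.00 equiv |
| precatalyst | 0.1 mol% | 0.1 mol% | 0.1 mol% |
| impurity | 0.24 mM | 0.24 mM | 0.24 mM |
| remark | run made earlier | run made earlier |  |
| time |  |  | 25 min |

- dawn (time / min: left-handed product / %, right-handed product / %): 5.00: 0.1, 0.8; 10.0: 0, 1.3; 15.0: 2.4, 0.1; 20.0: 0.7, 0; 25.0: 2.8, 2.7; 30.0: 2.8, 1.3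
- dusk (time / min: left-handed product / %, right-handed product / %): 2.00: 0, 1.0; 6.00: 2.0, 3.3; 10.0: 4.0, 3.8; 15.0: 9.3, 5.4; 25.0: 20.0, 12.1; 30.0: 21.7, 15.1

(readings scatter by 1 percentage point)

- left-handed product and right-handed product together, in percent of the left-handed substrate and right-handed substrate charged together, at 25 min
- excess of left-handed product over right-handed product in the product at 25 min
- whether the exchange between left-handed substrate and right-handed substrate keeps pace with the reaction: how far the product's excess at 25 min gets from its value without exchange to its value with instant exchange (above 80% keeps pace, below 20% hardly takes part, else lags behind)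

- free catalyst is single-handed; left-handed substrate and right-handed substrate are mirror images of each other, charged as a racemate, each of them at the stated concentration
- an excess is the difference of the two amounts in percent of their sum
- an excess is below zero if the other one leads

Open the account of the flask with the precatalyst, reckoned on the left-handed substrate: credit 0.510 mM. Debit the impurity, the limiting reagent of this poisoning, at 0.24 mM, less than the credit. Call the balance the surplus catalyst, S, the catalyst charged minus the impurity charged: 0.270 mM. The same books close at 0.0200 mM for dawn and 0.140 mM for dusk, so the dawn run, the slower in its readings, has less surplus than the dusk run.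

Now spend S. Treat the two substrates as one pool with a mean constant k, assume first order in the pool, in S and in the coupling partner B, and hold B at its charge. Integrating this pseudo-first-order loss gives K = k·B·S·t, where K is the negative logarithm of the unreacted fraction. Dusk reads 32.1% at 25.0 min, so K = 0.387. At the same time the flask has B·S larger by a factor of 2.59, so K = 1.00 and I reckon y = 63.3%.

Pooling the dusk readings from 15.0 min onward gives an excess of 22.0%, which I carry over to the flask. Instant exchange between the two substrates holds the product's excess level as conversion climbs, but these readings are too scattered to show how near the dusk run comes to that, so my call of keeps pace is tentative.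

The forecast gives 48% (38% to 60%), 19% (10% to 29%) and hardly takes part, remarking “The data barely separate these limits”.

The flask gives 60.1% and 21.2%, and the exchange keeps pace, going 88% of the way.

    free catalyst + impurity → spent catalyst (k = 1500 /M/s)
    precatalyst → free catalyst (k = 0.00440 /s)
    coupling partner + free catalyst + left-handed substrate → free catalyst + left-handed product (k = 2.20 /M²/s)
    left-handed substrate ⇌ right-handed substrate (k = 0.00690 /s)
    coupling partner + free catalyst + right-handed substrate → free catalyst + right-handed product (k = 1.40 /M²/s)

At 25.0 min the flask holds 52.8% of its catalyst as free catalyst, 47.1% as spent catalyst and 0.136% as precatalyst, and S is 52.9% of the charge. Apply S to the neighbour with 0.04 mol% of precatalyst: S = −0.0360 mM, a deficit. That neighbour reaches 0.461% at 25.0 min and keeps 15.1% of its impurity, which is 0.0362 mM.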